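## The problem

The target 26 is a 3,3''-linked biflavanone: two 5,7-dihydroxychroman-4-ones joined by the C3–C3'' single bond, so that C2, C3, C3'' and C2'' are four contiguous stereocentres. The halves differ only in ring B (4'-OMe in one, 4'''-OH in the other), so the two aryl groups must enter one after the other. Both halves are 2,3-trans with the same (2S,3R) configuration, so fixing C2 and C2'' as S and placing each C3 anti to its own C2 oxygen also fixes the C3/C3'' relationship. C2 and C2'' are benzylic ether carbons that cannot be corrected without opening ring C, whereas C3 and C3'' lie α to the C4 ketones and prefer trans; since a base that enolises C4 can also open ring C by retro-oxa-Michael reaction and scramble C2, all four centres are best set before the rings exist. The sensitive parts are the phloroglucinol rings A, the base-labile rings C, and the need to free five phenols while the 4'-methyl ether stays. The feature that is exploited is the substitution of ring A: O1 sits on C8a, the C4 ketone on the neighbouring C4a, and the other two oxygens on C5 and C7. This 1,3,5-trioxygenated benzene maps onto a 4,6-dioxygenated 2-pyrone (its C6–O becomes C8a–O1, its C4–O becomes C7–O) joined across C8a–C4a and C6–C5 to an alkoxy-ynone whose ynol oxygen becomes the C5 oxygen. Rings A and C can thus be made together while C2 and C3 stay untouched.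

## Retrosynthesis

26 from 25. Only O–alkyl bonds are cut: three benzyl ethers and the two 5-ethyl ethers. The ethyl groups are the price of the ynol ether used in the key step; they sit peri to the C4 carbonyls and can be removed by chelation, which the 4'-methyl ether cannot. The forward step must spare ring C and the one methyl ether.

25 from 21. In each half C8a–C4a and C6–C5 are cut, which opens ring A and ring C at once and leads back to the open-chain bis(ynone) bis(pyronyl ether) 21. Against an aryl ketone disconnection (two hindered 2,6-dioxygenated aryl ketones) or an O1–C2 disconnection (substitution at a stereogenic benzylic carbon), this cut leaves C2 and C3 alone and writes the phloroglucinol pattern into the precursor. Compound 21 has no aromatic ring A at all; as an octa-1,7-diyne-3,6-dione it carries the two aryl(pyronyloxy)methyl groups at C4 and C5, between the two ynone carbonyls. The forward reaction must run as a twofold intramolecular [4+2] cycloaddition and CO2 loss, without base.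

21 from 20 and 19. The C4 and C4'' ketones are traced back to carbinols (20) and these to their silyl ethers (19). A ketone β to a pyronyloxy leaving group is prone to elimination, and a free alkoxide next to an alkoxy-ynone would cyclise onto it. The ynones are therefore unveiled in the last step before heating, by a neutral oxidation.

19 from 13 and 18. The bond between the benzylic oxygen and pyrone C6 (the future O1–C8a bond) is cut, which gives the diol 13 and the 6-chloropyrone 18. The pyrone must come after every hydride and acetylide step, since it would not survive them. It must also come while C4 is still a protected carbinol, so that no carbonyl lies β or γ to the alkoxide. Because the alcohol C–O bond is not broken, C2 and C2'' keep their configuration.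

18 from 16 and 17, and 16 from 14. The benzyl ether is cut to 6-chloro-4-hydroxy-2-pyrone 16 and benzyl alcohol 17. The pyrone ring of 16 is cut into two molecules of malonyl dichloride 14: C-acylation of one molecule by the other and lactonisation give the pyrone carbonyl chloride 15, and hydrolysis with loss of CO2 removes the sixth carbon. The forward reaction therefore consumes two equivalents of 14 for each pyrone.

13 from 12, and 12 from 9 and 10. The two C4–alkyne bonds are cut to the dialdehyde 9 and ethoxyacetylene 10. Addition to an aldehyde is preferred over acylation of the acetylide because it delivers the protected carbinol needed for the pyranylation. The new carbinol centres are later oxidised, so their configuration does not matter. The benzylic oxygens carry TMS and the propargylic oxygens TBS, so that base-catalysed methanolysis can free only the former.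

9 from 8 and 7. The aldehydes are traced to the primary alcohols 8 and these to the acyl groups of the bis(imide) 7. Reducing carbinol-bearing esters instead was set aside: each free benzylic hydroxyl is γ to the carboxyl of the other half and would lactonise, and the stable cis-fused dilactone corresponds to the 2,3-cis series.

7 from 5 and 6, 5 from 3 and 4, 3 from 1 and 2. The C2''–C3'' and C2–C3 bonds are cut as two anti-aldol reactions of the succinyl bis(imide) 3, first with 4-methoxybenzaldehyde 4 and then with 4-(benzyloxy)benzaldehyde 6. Both new stereodiads are controlled by the same auxiliary in the same sense, which gives the pseudo-C2-symmetric (anti, anti) array with both carbinols S. The forward reactions must stop cleanly after the first aldol and must overcome hindrance in the second.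

Assumption: the MgCl2-catalysed anti-aldol of (4S)-4-benzyl-N-acyloxazolidinones is taken to add the aldehyde to the chelated Z-enolate on the face away from the benzyl group (R acyl carbon, anti carbinol); should the opposite sense be found, the (4R)-auxiliary would be used with no other change.

## Roads not taken

Alternative 1: The cut is at C3''–C2'' and at the lactone C–O bond: the enolate of the lactone imide A1 would add to 4-(benzyloxy)benzaldehyde, and the aldolate would displace the oxazolidinone to give the cis-fused dilactone A2.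
- Merits: the two aryl groups enter in sequence, the bicyclic template is rigid, and C2 and C2'' are set early by well-tried lactone chemistry. At the skeleton stage this road is more secure than the chosen one.
- Weak points: in A2 the exo aryl groups stand syn to the neighbouring ring-fusion substituents, which corresponds to 2,3-cis flavanones, so C3 and C3'' would have to be inverted after ring closure by base, with the risk to C2 described above. The aldehyde should also approach the lactone enolate anti to the C3 acyl group, which places the aldolate trans to the group it must displace. Both rings A and both O1–C8a bonds would still have to be attached to two hindered lactone carbonyls.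
- Comparison: the chosen plan sets the anti relationships directly and builds ring A from the chain; against the better-known chemistry of A2 it has to set a key step without direct precedent.

Alternative 2: The cut is at C4a–C5 in both halves: Mg(OMe)2 would turn the bis(dihydropyranone) A3, which carries two β,δ-diketo ester chains, into its dienolates, which close onto the terminal esters and aromatise to A4.
- Merits: the step follows the biosynthetic logic, has closer precedent than a pyrone cycloaddition, and delivers rings A with free 5- and 7-hydroxyls, so only one benzyl ether remains to be removed. In endgame economy this road is better.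
- Weak points: A3 is a polycarbonyl compound with many enolisable sites. The basic closure acts on a ring C that can open by retro-oxa-Michael reaction and on C3 and C3'', which are α to ketones. Other foldings of the triketo chain (pyrone or resorcylate formation) compete, and the assembly of A3 is long.
- Comparison: the chosen plan offers a neutral, thermal ring formation that leaves the four stereocentres untouched, and a precursor made from robust pieces; it pays with two extra dealkylations at C5.

Alternative 3: The cut is at C4–C3 and C4''–C3'': a thiazolium-derived carbene would convert one formyl group of the bis(aryl ether) A5 into an acyl anion equivalent that adds across the alkyne, and the second would add to the resulting enone, giving the pentabenzyl ether A6.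
- Merits: the plan is the most convergent of the four. Ring A is bought as a salicylaldehyde and not built, both rings C close in one catalytic operation, and the reaction types are known.
- Weak points: C3 and C3'' are both created in the cascade, one by protonation and one in the Stetter step, under a basic catalyst, so their configuration relative to C2 and to each other rests on thermodynamics. 2,6-Disubstituted benzaldehydes form the carbene adduct reluctantly. The two aryl ethers of A5 must be made at propargylic, benzylic carbons that ionise easily.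
- Comparison: if the cascade gave the trans,trans isomer, this road would be shorter than the chosen one. The chosen plan sets all four centres by auxiliary control before the key step, at the cost of more steps.

Key step: step 13

## Steps

Step 1
Reactants: 1 (4S)-4-benzyl-1,3-oxazolidin-2-one; 2 succinyl chloride
Product: 3 1,4-bis[(4S)-4-benzyl-2-oxo-1,3-oxazolidin-3-yl]butane-1,4-dione
Conditions: 1 (2.05 equiv), n-BuLi, THF, −78 °C; then 2, −78 to 0 °C
Reagents that add atoms: none
Why: N-acylation of the lithiated oxazolidinone by an acid chloride is the standard way to N-acyl imides and should proceed at both ends of the diacid chloride.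

Step 2
Reactants: 3 bis(imide); 4 4-methoxybenzaldehyde
Product: 5 (2R)-1,4-bis[(4S)-4-benzyl-2-oxo-1,3-oxazolidin-3-yl]-2-[(S)-(4-methoxyphenyl)(trimethylsilyloxy)methyl]butane-1,4-dione
Conditions: MgCl2 (0.2 equiv), Et3N, TMSCl, EtOAc, 23 °C; 3 in twofold excess, recovered
Reagents that add atoms: chlorotrimethylsilane, C[Si](C)(C)Cl
Why: MgCl2-catalysed anti-aldol reaction of an N-acyloxazolidinone under soft enolisation; the chelated Z-enolate should be attacked on the face away from the benzyl group through a boat transition state, which sets C3 as R and C2 as S (anti), and silylation of the aldolate turns the catalyst over. Excess 3 and the slower enolisation of the hindered mono-adduct should stop the reaction after one aldol.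

Step 3
Reactants: 5 mono-aldol silyl ether; 6 4-(benzyloxy)benzaldehyde
Product: 7 (2R,3R)-1,4-bis[(4S)-4-benzyl-2-oxo-1,3-oxazolidin-3-yl]-2-[(S)-[4-(benzyloxy)phenyl](trimethylsilyloxy)methyl]-3-[(S)-(4-methoxyphenyl)(trimethylsilyloxy)methyl]butane-1,4-dione
Conditions: MgCl2 (0.5 equiv), Et3N, TMSCl, EtOAc, 23 °C
Reagents that add atoms: chlorotrimethylsilane, C[Si](C)(C)Cl
Why: The same MgCl2-catalysed anti-aldol reaction at the remaining methylene; the second auxiliary should impose the same facial sense and set C3'' as R and C2'' as S, giving the pseudo-C2-symmetric array. The already substituted imide is held by allylic strain and should not enolise, so the silyloxy group is not eliminated.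

Step 4
Reactants: 7 bis(aldol) bis(imide)
Product: 8 (2S,3S)-2-[(S)-[4-(benzyloxy)phenyl](trimethylsilyloxy)methyl]-3-[(S)-(4-methoxyphenyl)(trimethylsilyloxy)methyl]butane-1,4-diol
Conditions: LiBH4, MeOH (2 equiv), THF, 0 °C
Reagents that add atoms: none
Why: Reductive cleavage of N-acyloxazolidinones by LiBH4 gives the primary alcohols and returns the auxiliary; the hindered secondary TMS ethers and the stereocentres should be unaffected (the descriptors at the core carbons change only because the substituent priorities change).

Step 5
Reactants: 8 diol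
Product: 9 (2R,3R)-2-[(S)-[4-(benzyloxy)phenyl](trimethylsilyloxy)methyl]-3-[(S)-(4-methoxyphenyl)(trimethylsilyloxy)methyl]butanedial
Conditions: Dess–Martin periodinane, pyridine, CH2Cl2, 0 °C; used without storage
Reagents that add atoms: none
Why: Dess–Martin oxidation of primary alcohols under pyridine buffering is non-basic and non-acidic enough to keep the α-stereocentres and the TMS ethers.

Step 6
Reactants: 9 dialdehyde; 10 ethoxyacetylene
Product: 12 3,6-bis(tert-butyldimethylsilyloxy)-1,8-diethoxy-4-[(S)-(4-methoxyphenyl)(trimethylsilyloxy)methyl]-5-[(S)-[4-(benzyloxy)phenyl](trimethylsilyloxy)methyl]octa-1,7-diyne (C4 and C5 as in 9; C3 and C6 epimers), via dilithium bis(propargylic alkoxide) 11 (not isolated)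
Conditions: 10, n-BuLi, THF, −78 °C; add 9; then TBSOTf, −78 to 0 °C
Reagents that add atoms: tert-butyldimethylsilyl trifluoromethanesulfonate, CC(C)(C)[Si](C)(C)OS(=O)(=O)C(F)(F)F
Why: 1,2-Addition of a lithium acetylide to an aldehyde at low temperature is faster than enolisation, and the lithium alkoxides are silylated in the same flask; the new carbinol centres are oxidised later, so their configuration is irrelevant. TMS does not migrate because that would trade the more stable propargylic alkoxide for a benzylic one.

Step 7
Reactants: 12 fully silylated bis(ynol ether)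
Product: 13 3,6-bis(tert-butyldimethylsilyloxy)-1,8-diethoxy-4-[(S)-hydroxy(4-methoxyphenyl)methyl]-5-[(S)-[4-(benzyloxy)phenyl](hydroxy)methyl]octa-1,7-diyne (C4 and C5 as in 9; C3 and C6 epimers)
Conditions: K2CO3 (0.2 equiv), MeOH, 0 °C
Reagents that add atoms: none
Why: Base-catalysed methanolysis cleaves TMS ethers far faster than secondary TBS ethers, and ynol ethers are stable to base, so only the benzylic hydroxyls are freed.

Step 8
Reactants: 14 malonyl dichloride (two molecules, which condense with each other)
Product: 16 6-chloro-4-hydroxy-2H-pyran-2-one, via 6-chloro-4-hydroxy-2-oxo-2H-pyran-3-carbonyl chloride 15 (not isolated)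
Conditions: 14 (2 equiv per pyrone), neat, 20 to 50 °C (HCl evolves); then H2O (1 equiv per pyrone), dioxane, 40 °C (HCl and CO2 evolve)
Reagents that add atoms: malonyl dichloride (the second molecule of 14), O=C(Cl)CC(=O)Cl
Why: Self-condensation of malonyl dichloride: the methylene of one molecule is C-acylated by a second molecule, and the enol oxygen of the resulting β-keto acid chloride closes onto an acid chloride group to give the six-carbon pyrone carbonyl chloride 15 with loss of two HCl. Water then hydrolyses the 3-carbonyl chloride to the vinylogous β-keto acid, which decarboxylates on warming, so five of the six carbons of two molecules of 14 end up in 16.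

Step 9
Reactants: 16 6-chloro-4-hydroxy-2H-pyran-2-one; 17 benzyl alcohol
Product: 18 4-(benzyloxy)-6-chloro-2H-pyran-2-one
Conditions: PPh3, DIAD (premixed), THF, 0 °C
Reagents that add atoms: none
Why: Mitsunobu O-alkylation of acidic 4-hydroxy-2-pyrones gives mainly the 4-alkoxy-2-pyrone and needs no free base, so the pyronate has little chance to displace the 6-chloride of a second molecule.

Step 10
Reactants: 13 diol; 18 4-(benzyloxy)-6-chloro-2H-pyran-2-one
Product: 19 3,6-bis(tert-butyldimethylsilyloxy)-1,8-diethoxy-4-[(S)-{[4-(benzyloxy)-2-oxo-2H-pyran-6-yl]oxy}(4-methoxyphenyl)methyl]-5-[(S)-[4-(benzyloxy)phenyl]{[4-(benzyloxy)-2-oxo-2H-pyran-6-yl]oxy}methyl]octa-1,7-diyne (C3 and C6 epimers)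
Conditions: NaH added to 13 and 18 (2.5 equiv), THF, −20 to 0 °C
Reagents that add atoms: none
Why: Addition–elimination of an alkoxide at C6 of a 6-chloro-2-pyrone (a vinylogous acyl chloride carbon bound to the ring oxygen), with chloride as by far the best leaving group; the alcohol C–O bonds are not broken, so C2 and C2'' are retained. Generating the alkoxide in the presence of the electrophile should keep its lifetime short.

Step 11
Reactants: 19 bis(pyronyl ether) bis(silyl ether)
Product: 20 1,8-diethoxy-4-[(S)-{[4-(benzyloxy)-2-oxo-2H-pyran-6-yl]oxy}(4-methoxyphenyl)methyl]-5-[(S)-[4-(benzyloxy)phenyl]{[4-(benzyloxy)-2-oxo-2H-pyran-6-yl]oxy}methyl]octa-1,7-diyne-3,6-diol (C3 and C6 epimers)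
Conditions: HF·pyridine, excess pyridine, THF, 0 to 20 °C
Reagents that add atoms: none
Why: Fluoride desilylation under pyridine-buffered conditions forms no alkoxide, so the vinylogous acyl (pyronyl) group should not migrate to the neighbouring oxygen, and the medium is only weakly acidic towards the ynol ethers.

Step 12
Reactants: 20 bis(propargylic alcohol)
Product: 21 (4R,5R)-1,8-diethoxy-4-[(S)-{[4-(benzyloxy)-2-oxo-2H-pyran-6-yl]oxy}(4-methoxyphenyl)methyl]-5-[(S)-[4-(benzyloxy)phenyl]{[4-(benzyloxy)-2-oxo-2H-pyran-6-yl]oxy}methyl]octa-1,7-diyne-3,6-dione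
Conditions: MnO2 (activated, excess), CH2Cl2, 20 °C; filtered and used at once
Reagents that add atoms: none
Why: MnO2 oxidation of propargylic alcohols to ynones is neutral, releases no carboxylic acid that could add to the ynol ethers, and converges all carbinol epimers to one compound.

Step 13
Reactants: 21 bis(ynone) bis(pyronyl ether)
Product: 25 (2S,3R)-7-(benzyloxy)-3-[(2S,3R)-7-(benzyloxy)-2-[4-(benzyloxy)phenyl]-5-ethoxy-4-oxochroman-3-yl]-5-ethoxy-2-(4-methoxyphenyl)chroman-4-one, via first bridged lactone cycloadduct 22 (not isolated), via half-cyclised monoflavanone 23 (not isolated), via second bridged lactone cycloadduct 24 (not isolated)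
Conditions: toluene (0.005 M, degassed), 2,6-di-tert-butyl-4-methylpyridine (0.2 equiv), 80 to 100 °C
Reagents that add atoms: none
Why: Proposed new method: each 4-benzyloxy-6-alkoxy-2-pyrone is an electron-rich diene whose nucleophilic C3 is matched with the electrophilic, ethoxy-bearing carbon of the push–pull ynone and whose acetal-like C6 is matched with the ynone α-carbon, so an asynchronous intramolecular [4+2] cycloaddition should form C6–C5 and C8a–C4a (flavanone numbering) and give a 2-oxabicyclo[2.2.2]octadienone that loses CO2 by retro-[4+2]. The closest known reaction types are intramolecular Diels–Alder reactions of 2-pyrones with tethered alkynes followed by CO2 extrusion and the benzannulation of 6-alkoxy-2-pyrones with electron-poor dienophiles; new are the tether through the pyrone 6-oxygen, the alkoxy-ynone partner and the twofold operation. Ring C closes as a six-membered ring through the four-atom tether O1–C2–C3–C4 that links pyrone C6 to the ynone α-carbon, whereas pairing with the ynone of the other half would need a seven-membered ring; ring A closes in the cycloaddition itself and becomes aromatic when CO2 leaves. No lasting stereocentre is formed, because the bridgehead carbons of 22 and 24 become sp2 on decarboxylation, so either pyrone face may react, and C2, C3, C2'' and C3'' are not touched. The step needs regiocontrol, which the tether and the polarity match enforce, and chemoselectivity over β-elimination of the pyronyloxy groups and retro-ene loss of ethylene from the ethoxyalkynes, which the absence of base, the hindered pyridine as acid scavenger and a temperature at or below 100 °C are meant to secure.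

Step 14
Reactants: 25 protected biflavanone
Product: 26 (2S,3R)-3-[(2S,3R)-5,7-dihydroxy-2-(4-hydroxyphenyl)-4-oxochroman-3-yl]-5,7-dihydroxy-2-(4-methoxyphenyl)chroman-4-one
Conditions: BCl3 (excess), pentamethylbenzene, CH2Cl2, −78 to 0 °C; MeOH quench
Reagents that add atoms: none
Why: Lewis-acid dealkylation: BCl3 with pentamethylbenzene as cation scavenger cleaves aryl benzyl ethers at low temperature, and the 5-ethyl ethers are cleaved through the boron chelate with the C4 carbonyl. The 4'-methyl ether cannot chelate and should survive.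

## Compound list

1 | (4S)-4-benzyl-1,3-oxazolidin-2-one | O=C1N[C@@H](Cc2ccccc2)CO1 | starting material
2 | succinyl chloride | ClC(=O)CCC(=O)Cl | starting material
3 | 1,4-bis[(4S)-4-benzyl-2-oxo-1,3-oxazolidin-3-yl]butane-1,4-dione | O=C(CCC(=O)N1[C@@H](Cc2ccccc2)COC1=O)N1[C@@H](Cc2ccccc2)COC1=O | intermediate
4 | 4-methoxybenzaldehyde | COc1ccc(C=O)cc1 | starting material
5 | (2R)-1,4-bis[(4S)-4-benzyl-2-oxo-1,3-oxazolidin-3-yl]-2-[(S)-(4-methoxyphenyl)(trimethylsilyloxy)methyl]butane-1,4-dione | COc1ccc([C@@H](O[Si](C)(C)C)[C@H](C(=O)N2[C@@H](Cc3ccccc3)COC2=O)CC(=O)N2[C@@H](Cc3ccccc3)COC2=O)cc1 | intermediate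
6 | 4-(benzyloxy)benzaldehyde | O=Cc1ccc(OCc2ccccc2)cc1 | starting material
7 | (2R,3R)-1,4-bis[(4S)-4-benzyl-2-oxo-1,3-oxazolidin-3-yl]-2-[(S)-[4-(benzyloxy)phenyl](trimethylsilyloxy)methyl]-3-[(S)-(4-methoxyphenyl)(trimethylsilyloxy)methyl]butane-1,4-dione | COc1ccc([C@@H](O[Si](C)(C)C)[C@H](C(=O)N2[C@@H](Cc3ccccc3)COC2=O)[C@@H](C(=O)N2[C@@H](Cc3ccccc3)COC2=O)[C@H](O[Si](C)(C)C)c2ccc(OCc3ccccc3)cc2)cc1 | intermediate
8 | (2S,3S)-2-[(S)-[4-(benzyloxy)phenyl](trimethylsilyloxy)methyl]-3-[(S)-(4-methoxyphenyl)(trimethylsilyloxy)methyl]butane-1,4-diol | COc1ccc([C@@H](O[Si](C)(C)C)[C@H](CO)[C@@H](CO)[C@H](O[Si](C)(C)C)c2ccc(OCc3ccccc3)cc2)cc1 | intermediate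
9 | (2R,3R)-2-[(S)-[4-(benzyloxy)phenyl](trimethylsilyloxy)methyl]-3-[(S)-(4-methoxyphenyl)(trimethylsilyloxy)methyl]butanedial | COc1ccc([C@@H](O[Si](C)(C)C)[C@H](C=O)[C@@H](C=O)[C@H](O[Si](C)(C)C)c2ccc(OCc3ccccc3)cc2)cc1 | intermediate
10 | ethoxyacetylene | CCOC#C | starting material
11 | dilithium bis(propargylic alkoxide) from 9 and two lithium ethoxyacetylides (carbinol epimers) | COc1ccc([C@@H](O[Si](C)(C)C)[C@H](C([O-])C#COCC)[C@@H](C([O-])C#COCC)[C@H](O[Si](C)(C)C)c2ccc(OCc3ccccc3)cc2)cc1.[Li+].[Li+] | intermediate (not isolated)
12 | 3,6-bis(tert-butyldimethylsilyloxy)-1,8-diethoxy-4-[(S)-(4-methoxyphenyl)(trimethylsilyloxy)methyl]-5-[(S)-[4-(benzyloxy)phenyl](trimethylsilyloxy)methyl]octa-1,7-diyne (C4, C5 as in 9; C3, C6 epimers) | COc1ccc([C@@H](O[Si](C)(C)C)[C@H](C(O[Si](C)(C)C(C)(C)C)C#COCC)[C@@H](C(O[Si](C)(C)C(C)(C)C)C#COCC)[C@H](O[Si](C)(C)C)c2ccc(OCc3ccccc3)cc2)cc1 | intermediate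
13 | 3,6-bis(tert-butyldimethylsilyloxy)-1,8-diethoxy-4-[(S)-hydroxy(4-methoxyphenyl)methyl]-5-[(S)-[4-(benzyloxy)phenyl](hydroxy)methyl]octa-1,7-diyne (C3, C6 epimers) | COc1ccc([C@@H](O)[C@H](C(O[Si](C)(C)C(C)(C)C)C#COCC)[C@@H](C(O[Si](C)(C)C(C)(C)C)C#COCC)[C@H](O)c2ccc(OCc3ccccc3)cc2)cc1 | intermediate
14 | malonyl dichloride | O=C(Cl)CC(=O)Cl | starting material
15 | 6-chloro-4-hydroxy-2-oxo-2H-pyran-3-carbonyl chloride | O=C(Cl)c1c(O)cc(Cl)oc1=O | intermediate (not isolated)
16 | 6-chloro-4-hydroxy-2H-pyran-2-one | O=c1cc(O)cc(Cl)o1 | intermediate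
17 | benzyl alcohol | OCc1ccccc1 | starting material
18 | 4-(benzyloxy)-6-chloro-2H-pyran-2-one | O=c1cc(OCc2ccccc2)cc(Cl)o1 | intermediate
19 | bis(pyronyl ether) bis(TBS ether): 3,6-bis(tert-butyldimethylsilyloxy)-1,8-diethoxy-4-[(S)-{[4-(benzyloxy)-2-oxo-2H-pyran-6-yl]oxy}(4-methoxyphenyl)methyl]-5-[(S)-[4-(benzyloxy)phenyl]{[4-(benzyloxy)-2-oxo-2H-pyran-6-yl]oxy}methyl]octa-1,7-diyne (C3, C6 epimers) | COc1ccc([C@@H](Oc2cc(OCc3ccccc3)cc(=O)o2)[C@H](C(O[Si](C)(C)C(C)(C)C)C#COCC)[C@@H](C(O[Si](C)(C)C(C)(C)C)C#COCC)[C@H](Oc2cc(OCc3ccccc3)cc(=O)o2)c2ccc(OCc3ccccc3)cc2)cc1 | intermediate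
20 | bis(pyronyl ether) diol: 1,8-diethoxy-4-[(S)-{[4-(benzyloxy)-2-oxo-2H-pyran-6-yl]oxy}(4-methoxyphenyl)methyl]-5-[(S)-[4-(benzyloxy)phenyl]{[4-(benzyloxy)-2-oxo-2H-pyran-6-yl]oxy}methyl]octa-1,7-diyne-3,6-diol (C3, C6 epimers) | COc1ccc([C@@H](Oc2cc(OCc3ccccc3)cc(=O)o2)[C@H](C(O)C#COCC)[C@@H](C(O)C#COCC)[C@H](Oc2cc(OCc3ccccc3)cc(=O)o2)c2ccc(OCc3ccccc3)cc2)cc1 | intermediate
21 | (4R,5R)-1,8-diethoxy-4-[(S)-{[4-(benzyloxy)-2-oxo-2H-pyran-6-yl]oxy}(4-methoxyphenyl)methyl]-5-[(S)-[4-(benzyloxy)phenyl]{[4-(benzyloxy)-2-oxo-2H-pyran-6-yl]oxy}methyl]octa-1,7-diyne-3,6-dione | COc1ccc([C@@H](Oc2cc(OCc3ccccc3)cc(=O)o2)[C@H](C(=O)C#COCC)[C@@H](C(=O)C#COCC)[C@H](Oc2cc(OCc3ccccc3)cc(=O)o2)c2ccc(OCc3ccccc3)cc2)cc1 | intermediate (key-step precursor)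
22 | first bridged lactone cycloadduct: the methoxyphenyl half as a 2-oxabicyclo[2.2.2]octa-5,7-dien-3-one fused to ring C, the other half unchanged (bridgeheads undefined; which half reacts first is immaterial) | COc1ccc([C@H]2OC34C=C(OCc5ccccc5)C(C(=O)O3)C(OCC)=C4C(=O)[C@@H]2[C@@H](C(=O)C#COCC)[C@H](Oc2cc(OCc3ccccc3)cc(=O)o2)c2ccc(OCc3ccccc3)cc2)cc1 | intermediate (not isolated)
23 | half-cyclised monoflavanone: (2S,3R)-7-(benzyloxy)-5-ethoxy-2-(4-methoxyphenyl)chroman-4-one carrying at C3 the unchanged pyronyloxy ynone half | COc1ccc([C@H]2Oc3cc(OCc4ccccc4)cc(OCC)c3C(=O)[C@@H]2[C@@H](C(=O)C#COCC)[C@H](Oc2cc(OCc3ccccc3)cc(=O)o2)c2ccc(OCc3ccccc3)cc2)cc1 | intermediate (not isolated)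
24 | second bridged lactone cycloadduct: 23 after cycloaddition of the second half (bridgeheads undefined) | COc1ccc([C@H]2Oc3cc(OCc4ccccc4)cc(OCC)c3C(=O)[C@@H]2[C@H]2C(=O)C3=C(OCC)C4C(=O)OC3(C=C4OCc5ccccc5)O[C@@H]2c2ccc(OCc3ccccc3)cc2)cc1 | intermediate (not isolated)
25 | (2S,3R)-7-(benzyloxy)-3-[(2S,3R)-7-(benzyloxy)-2-[4-(benzyloxy)phenyl]-5-ethoxy-4-oxochroman-3-yl]-5-ethoxy-2-(4-methoxyphenyl)chroman-4-one | COc1ccc([C@H]2Oc3cc(OCc4ccccc4)cc(OCC)c3C(=O)[C@@H]2[C@H]2C(=O)c3c(OCC)cc(OCc4ccccc4)cc3O[C@@H]2c2ccc(OCc3ccccc3)cc2)cc1 | intermediate (key-step product)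
26 | (2S,3R)-3-[(2S,3R)-5,7-dihydroxy-2-(4-hydroxyphenyl)-4-oxochroman-3-yl]-5,7-dihydroxy-2-(4-methoxyphenyl)chroman-4-one | COc1ccc([C@H]2Oc3cc(O)cc(O)c3C(=O)[C@@H]2[C@H]2C(=O)c3c(O)cc(O)cc3O[C@@H]2c2ccc(O)cc2)cc1 | target

## Step count and least certain steps

Total step count: 14. Longest linear sequence: 12 steps (steps 1 to 7 and 10 to 14); steps 8 and 9 form the two-step side branch to 18.

Step 13 (key step, proposed new method). The cycloaddition may be slower than the competing processes: elimination of the pyronyloxy groups through the C3 or C3'' enol, and retro-ene fragmentation of the ethoxyalkynes. The donor-substituted ynone may also fail to engage the electron-rich pyrone at a tolerable temperature, because the ethoxy group raises the dienophile LUMO. The fallback uses known chemistry, sets out from 9 and returns at 26. The aryllithium obtained by bromine–lithium exchange from 1,5-bis(benzyloxy)-2-bromo-3-fluorobenzene F1 (made by bromination of 1,3-bis(benzyloxy)-5-fluorobenzene) would be added to both aldehydes of 9 to give the bis(carbinol) F2. Dess–Martin oxidation would give the bis(aryl ketone) F3, and mild methanolysis of the TMS ethers the bis(β-hydroxy ketone) F4. K2CO3 in DMF would close both rings C by intramolecular substitution of fluoride (the established chromanone closure) to give the pentabenzyl ether F5, identical with A6. Hydrogenolysis with H2 over Pd/C would then give 26. In this fallback rings A are bought and not built, and C3 and C3'' pass through a base step in which the trans arrangement is the stable one.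

Step 10 (O-pyranylation). The hindered benzylic alkoxide may take the TBS group from the neighbouring propargylic oxygen through a six-membered transfer before it is trapped. It may also attack the lactone carbonyl or C4 of the chloropyrone, with ring opening or loss of benzyloxide, in place of C6. The fallback sets out from 13 and 18 and returns at 19 without new intermediates. The C–O bond would be formed by palladium-catalysed etherification of the 6-chloropyrone with the secondary alcohol (Pd2(dba)3, a bulky di-tert-butyl biarylphosphine, Cs2CO3, toluene), which needs no free alkali alkoxide.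

Step 11 (desilylation). Even buffered HF may add to the ynol ethers or hydrate them on work-up, and the long reaction time needed for hindered secondary TBS ethers may cost pyronyl groups. The fallback changes the order of events, sets out from 8 and returns at 20. The primary hydroxyls of 8 would be silylated (TBSCl, imidazole) to give the bis(TBS ether) F6, and the TMS ethers removed (K2CO3, MeOH) to give the benzylic diol F7. Pyranylation with 18 as in step 10 would give the bis(pyronyl ether) F8, now on a less crowded substrate. The primary TBS ethers would be removed with HF·pyridine before any ynol ether is present, to give the diol F9, and Dess–Martin oxidation would give the dialdehyde F10. The alkynes would then be introduced with the weakly basic ethoxyethynyltitanium reagent from lithium ethoxyacetylide and ClTi(OiPr)3, which gives 20 directly.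

Step 3 (second aldol). Enolisation of the methylene next to the substituted centre may be too slow under catalytic soft enolisation, and the resident stereocentre may oppose the auxiliary (mismatched double stereodifferentiation), leading to poor facial selectivity. The fallback sets out from 1 and returns at 8, so it also replaces steps 1, 2 and 4. Auxiliary 1 would be acylated with mono-tert-butyl succinate (pivaloyl mixed anhydride) to give the imide F11, and the same MgCl2-catalysed anti-aldol with 4 would give the silyl ether F12, with no question of mono-selectivity. LiBH4 would cleave the auxiliary, and the primary alkoxide would close onto the tert-butyl ester to give the β-substituted γ-lactone F13. The lithium enolate of F13 would add to 6 anti to the ring substituent, which is the relationship needed between C3 and C3''; the E-enolate geometry of a lactone favours the anti carbinol, and TMSCl would trap the aldolate as the trans-disubstituted lactone F14. LiAlH4 would then reduce the lactone of F14 to 8.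

Step 14 (global dealkylation). BCl3 may open ring C at the 4-methoxybenzylic C2–O1 bond and so epimerise C2. Benzyl cations may alkylate the electron-rich rings A if the scavenger is too slow, and the 5-ethyl ethers may resist. The fallback sets out from 25 and returns at 26 in two stages. Hydrogenolysis (H2, Pd/C, EtOAc) would remove the three benzyl groups without any Lewis acid and give the 5,5''-di-O-ethyl ether F15. MgI2 etherate would then cleave only the chelated ethyl ethers.

## Further compounds

F1 | step 13 | 1,5-bis(benzyloxy)-2-bromo-3-fluorobenzene | Fc1cc(OCc2ccccc2)cc(OCc2ccccc2)c1Br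
F2 | step 13 | bis(carbinol) from 9 and two 2,4-bis(benzyloxy)-6-fluorophenyllithium (carbinol epimers) | COc1ccc([C@@H](O[Si](C)(C)C)[C@H](C(O)c2c(F)cc(OCc3ccccc3)cc2OCc2ccccc2)[C@@H](C(O)c2c(F)cc(OCc3ccccc3)cc2OCc2ccccc2)[C@H](O[Si](C)(C)C)c2ccc(OCc3ccccc3)cc2)cc1
F3 | step 13 | (2R,3R)-1,4-bis[2,4-bis(benzyloxy)-6-fluorophenyl]-2-[(S)-[4-(benzyloxy)phenyl](trimethylsilyloxy)methyl]-3-[(S)-(4-methoxyphenyl)(trimethylsilyloxy)methyl]butane-1,4-dione | COc1ccc([C@@H](O[Si](C)(C)C)[C@H](C(=O)c2c(F)cc(OCc3ccccc3)cc2OCc2ccccc2)[C@@H](C(=O)c2c(F)cc(OCc3ccccc3)cc2OCc2ccccc2)[C@H](O[Si](C)(C)C)c2ccc(OCc3ccccc3)cc2)cc1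
F4 | step 13 | (2R,3R)-1,4-bis[2,4-bis(benzyloxy)-6-fluorophenyl]-2-[(S)-[4-(benzyloxy)phenyl](hydroxy)methyl]-3-[(S)-hydroxy(4-methoxyphenyl)methyl]butane-1,4-dione | COc1ccc([C@@H](O)[C@H](C(=O)c2c(F)cc(OCc3ccccc3)cc2OCc2ccccc2)[C@@H](C(=O)c2c(F)cc(OCc3ccccc3)cc2OCc2ccccc2)[C@H](O)c2ccc(OCc3ccccc3)cc2)cc1
F5 | step 13 | pentabenzyl ether of the target, (2S,3R,2''S,3''R) | COc1ccc([C@H]2Oc3cc(OCc4ccccc4)cc(OCc4ccccc4)c3C(=O)[C@@H]2[C@H]2C(=O)c3c(OCc4ccccc4)cc(OCc4ccccc4)cc3O[C@@H]2c2ccc(OCc3ccccc3)cc2)cc1
F0 | step 10 | none | none
F6 | step 11 | 1,4-bis(tert-butyldimethylsilyl) ether of 8 | COc1ccc([C@@H](O[Si](C)(C)C)[C@H](CO[Si](C)(C)C(C)(C)C)[C@@H](CO[Si](C)(C)C(C)(C)C)[C@H](O[Si](C)(C)C)c2ccc(OCc3ccccc3)cc2)cc1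
F7 | step 11 | benzylic diol from F6 after TMS removal | COc1ccc([C@@H](O)[C@H](CO[Si](C)(C)C(C)(C)C)[C@@H](CO[Si](C)(C)C(C)(C)C)[C@H](O)c2ccc(OCc3ccccc3)cc2)cc1
F8 | step 11 | bis(pyronyl ether) of F7 | COc1ccc([C@@H](Oc2cc(OCc3ccccc3)cc(=O)o2)[C@H](CO[Si](C)(C)C(C)(C)C)[C@@H](CO[Si](C)(C)C(C)(C)C)[C@H](Oc2cc(OCc3ccccc3)cc(=O)o2)c2ccc(OCc3ccccc3)cc2)cc1
F9 | step 11 | bis(pyronyl ether) butane-1,4-diol from F8 | COc1ccc([C@@H](Oc2cc(OCc3ccccc3)cc(=O)o2)[C@H](CO)[C@@H](CO)[C@H](Oc2cc(OCc3ccccc3)cc(=O)o2)c2ccc(OCc3ccccc3)cc2)cc1
F10 | step 11 | bis(pyronyl ether) butanedial from F9 | COc1ccc([C@@H](Oc2cc(OCc3ccccc3)cc(=O)o2)[C@H](C=O)[C@@H](C=O)[C@H](Oc2cc(OCc3ccccc3)cc(=O)o2)c2ccc(OCc3ccccc3)cc2)cc1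
F11 | step 3 | tert-butyl 4-[(4S)-4-benzyl-2-oxo-1,3-oxazolidin-3-yl]-4-oxobutanoate | CC(C)(C)OC(=O)CCC(=O)N1[C@@H](Cc2ccccc2)COC1=O
F12 | step 3 | tert-butyl (3R)-4-[(4S)-4-benzyl-2-oxo-1,3-oxazolidin-3-yl]-3-[(S)-(4-methoxyphenyl)(trimethylsilyloxy)methyl]-4-oxobutanoate | COc1ccc([C@@H](O[Si](C)(C)C)[C@H](C(=O)N2[C@@H](Cc3ccccc3)COC2=O)CC(=O)OC(C)(C)C)cc1
F13 | step 3 | (4S)-4-[(S)-(4-methoxyphenyl)(trimethylsilyloxy)methyl]dihydrofuran-2(3H)-one | COc1ccc([C@@H](O[Si](C)(C)C)[C@H](CO2)CC2=O)cc1
F14 | step 3 | trans-3,4-disubstituted lactone: 3-[(S)-[4-(benzyloxy)phenyl](trimethylsilyloxy)methyl]-4-[(S)-(4-methoxyphenyl)(trimethylsilyloxy)methyl]dihydrofuran-2(3H)-one, ring carbons as in 8 | COc1ccc([C@@H](O[Si](C)(C)C)[C@H](CO2)[C@@H](C2=O)[C@H](O[Si](C)(C)C)c2ccc(OCc3ccccc3)cc2)cc1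
F15 | step 14 | 5,5''-di-O-ethyl ether of the target | COc1ccc([C@H]2Oc3cc(O)cc(OCC)c3C(=O)[C@@H]2[C@H]2C(=O)c3c(OCC)cc(O)cc3O[C@@H]2c2ccc(O)cc2)cc1
A1 | alternative 1 | (4S)-4-benzyl-3-[2-(4-methoxyphenyl)-5-oxotetrahydrofuran-3-carbonyl]-1,3-oxazolidin-2-one, trans lactone | COc1ccc([C@H]2OC(=O)C[C@@H]2C(=O)N2[C@@H](Cc3ccccc3)COC2=O)cc1
A2 | alternative 1 | exo,exo-4-(4-methoxyphenyl)-8-[4-(benzyloxy)phenyl]-3,7-dioxabicyclo[3.3.0]octane-2,6-dione | COc1ccc([C@H]2OC(=O)[C@H]3[C@@H]2C(=O)O[C@@H]3c2ccc(OCc3ccccc3)cc2)cc1
A3 | alternative 2 | 3,3'-linked bis[2-aryl-6-(4-methoxy-2,4-dioxobutyl)-2,3-dihydro-4H-pyran-4-one] | COc1ccc([C@H]2OC(CC(=O)CC(=O)OC)=CC(=O)[C@@H]2[C@H]2C(=O)C=C(CC(=O)CC(=O)OC)O[C@@H]2c2ccc(OCc3ccccc3)cc2)cc1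
A4 | alternative 2 | 4'''-O-benzyl ether of the target | COc1ccc([C@H]2Oc3cc(O)cc(O)c3C(=O)[C@@H]2[C@H]2C(=O)c3c(O)cc(O)cc3O[C@@H]2c2ccc(OCc3ccccc3)cc2)cc1
A5 | alternative 3 | 1-(4-methoxyphenyl)-4-[4-(benzyloxy)phenyl]but-2-yne-1,4-diol bis[3,5-bis(benzyloxy)-2-formylphenyl] ether | COc1ccc([C@@H](Oc2cc(OCc3ccccc3)cc(OCc3ccccc3)c2C=O)C#C[C@H](Oc2cc(OCc3ccccc3)cc(OCc3ccccc3)c2C=O)c2ccc(OCc3ccccc3)cc2)cc1
A6 | alternative 3 | pentabenzyl ether of the target | COc1ccc([C@H]2Oc3cc(OCc4ccccc4)cc(OCc4ccccc4)c3C(=O)[C@@H]2[C@H]2C(=O)c3c(OCc4ccccc4)cc(OCc4ccccc4)cc3O[C@@H]2c2ccc(OCc3ccccc3)cc2)cc1
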